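The summer run holds more J than the dawn run, by a factor of 2.24, yet the last readings of the two runs are close: E 22.0% in dawn and 21.8% in summer.

| flask | Q | J | remark | time |
|---|---|---|---|---|
| dawn | 17 mM | 0.67 mol% | run made earlier |  |
| summer | 17 mM | 1.5 mol% | run made earlier |  |
| flask | 17 mM | 1 mol% |  | 12 d |

| run | time / d | Q / % | E / % |
|---|---|---|---|
| dawn | 0.625 | 3.8 | 16.9 |
| dawn | 1.67 | 5.5 | 20.5 |
| dawn | 3.00 | 4.7 | 20.5 |
| dawn | 5.00 | 4.5 | 21.3 |
| dawn | 8.00 | 4.0 | 22.0 |
| summer | 0.625 | 4.4 | 20.0 |
| summer | 1.67 | 3.1 | 21.8 |
| summer | 3.00 | 4.2 | 21.1 |
| summer | 5.00 | 5.3 | 22.0 |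
| summer | 8.00 | 4.4 | 21.8 |

(scatter of a reading: 0.5 percentage points)

- the reaction counts as stopped when no species that holds the Q changes by six tenths of a point or more over the second half of the time

* the state of affairs at 12 d: stopped, and by what, or still going (all of Q has reacted / it is still moving / no working catalyst is left / forward and back rates have come level)
* conversion of Q at 12 d
* amount of E at 12 d, in percent of the Q charged
* amount of L at 12 d, in percent of the Q charged

1. Main step first: J turns Q over, one way. Loading times time counts the turnovers on offer. The reference is the dawn run's second reading at 1.67 d, where E is within 1.5 percentage points of its last reading. Against it the flask has 10.7: this is the catalyst-time multiple, a flask's loading times time over that of the reference reading. The early readings climb with it: 0.374 gives E 16.9% in dawn, 0.838 gives 20.0% in summer, and 1 gives 20.5% in dawn. A one-way step sends Q towards zero.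

2. Add the way back. Q stops falling: the summer run reads 3.1% at 1.67 d and 4.4% at 8.00 d. Conversion therefore levels off short of completion, and the plateau is one of thermodynamic control.

3. Add a fading catalyst. Plateaus should then shift with loading, but the factor of 2.24 moves the last E reading by 0.2 points, less than the scatter of 0.5 points. L, by difference, is 73.8% in the summer run. With a multiple of 10.7, the flask should stand on this plateau.

The forecast says forward and back rates have come level, with conversion 95.6%, E 21.8% and L 73.8%: “A dying catalyst would give plateaus that depend on loading, and this one doesn't, so it looks like true equilibrium.”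

At 12 d the flask gives forward and back rates have come level, with conversion 95.7%, E 21.2% and L 74.5%.

    Q ⇌ E (K = 4.91, k = 0.0644 h⁻¹)
    2 J ⇌ Z, settled at all times (K = 2500 L mol⁻¹)
    E + J ⇌ L + J, rate k3*[J]*[E] forward; the back reaction follows from the equilibrium constant (K = 3.51, k = 857 L mol⁻¹ h⁻¹)
    L + J ⇌ Q + J, rate k4*[J]*[L] forward; the back reaction follows from the equilibrium constant (k = 4530 L mol⁻¹ h⁻¹)

In the flask at 12.0 d, Z, the paired form of J, holds 35.4% of the catalyst and J holds 64.6%. The dawn run, with the same pairing, keeps 71.2% of its catalyst as J, so with both sides counted alike the multiple of the flask is 9.71. The neighbour charged with 4 mol% of J has a multiple of 42.9, and with 41.5% of its catalyst as J, 25.0 counted alike; that neighbour holds E 21.2%.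

The earlier runs and the new flask come from a simulation for substances that don't exist, and the scatter is random.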